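**Plan**

1. Numbering: upper cis-decalin = ring A (C-1 to C-5 and C-10, exocyclic C-11 on C-4) and ring B (C-5 to C-10; Me on C-8, Me and CH2Ar on C-9); lower decalin = rings C and D (C-1′ to C-10′); C-12′ and C-11′ link C-5 to C-9′.
2. Cuts: the two O–S and two O–CH3 bonds, then C4–C5 (ring A), then C3–C4 (acetylide), then C5–C12′ (sp2–sp3 coupling), leaving a ring B enol triflate and a lower-decalin alkyl iodide.
3. Enabling feature: C-4 carries the exocyclic methylene and is bonded to the quaternary ring-fusion carbon C-5, so ring A can close by 6-exo-trig attack of a C-4 vinyl radical (from a C4≡C11 alkyne on a C-10 tether) on a C5=C6 alkene of ring B.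
4. Forward order: ring B (enone, two conjugate additions, allylation); rings C and D (conjugate addition, aldol ring closure, Johnson–Claisen); union at C5–C12′; chain extension; ring A last; phenol release and sulfation.
5. Stereochemistry: C-8 by enamine catalysis; C-9 and C-10 by substrate control from C-8; C-5 from C-10 in the ring closure (cis fusion); C-5′ by a chiral copper catalyst, C-8′ by equilibration, C-9′ by chirality transfer from a CBS-set carbinol.

Key step: step 18

Assumption: the target is taken as the free bis(hydrogen sulfate) as drawn; the pyridinium salt formed in the last step is converted into it on a proton-form sulfonic acid resin.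

**Route**

Step 1
Reactants: 1 propanal; 2 methyl vinyl ketone (but-3-en-2-one)
Product: 3 (S)-2-methyl-5-oxohexanal
Conditions: (R)-2-[methoxy(diphenyl)methyl]pyrrolidine (5 mol%), ethyl 3,4-dihydroxybenzoate (20 mol%), neat, 4 °C
Reagents that add atoms: none
Why: Enamine-catalysed Michael addition of an aldehyde to an enone, in which the (R)-prolinol ether shields one face of the E-enamine and is expected to set the methyl-bearing stereocenter (the future C-8) as S.

Step 2
Reactants: 3 (S)-2-methyl-5-oxohexanal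
Product: 4 (S)-4-methylcyclohex-2-en-1-one
Conditions: LiOH (0.1 equiv), i-PrOH, 25 °C
Reagents that add atoms: none
Why: Intramolecular aldol condensation of the 1,5-keto aldehyde under mild base should close the enone while leaving the stereocenter, now γ to the carbonyl, untouched.

Step 3
Reactants: 4 (S)-4-methylcyclohex-2-en-1-one; 5 2,5-dimethoxybenzyl chloride
Product: 8 (S)-3-(2,5-dimethoxybenzyl)-4-methylcyclohex-2-en-1-one, via (2,5-dimethoxybenzyl)magnesium chloride 6 (not isolated), via trans silyl enol ether 7 (not isolated)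
Conditions: 5, Mg, THF, 0 °C; then 4, CuBr·SMe2 (10 mol%), TMSCl, HMPA, −78 °C; crude 7: Pd(OAc)2 (10 mol%), O2 (1 atm), DMSO, 25 °C
Reagents that add atoms: none
Why: Copper-catalysed, TMSCl-accelerated conjugate addition of the benzylic Grignard reagent followed by Saegusa–Ito oxidation of the regiodefined silyl enol ether should return the enone with the arylmethyl group on the β-carbon; the transient C-3 stereocenter of 7 is removed again and C-4 (future C-8) is not touched.

Step 4
Reactants: 8 (S)-3-(2,5-dimethoxybenzyl)-4-methylcyclohex-2-en-1-one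
Product: 10 (2R,3S,4S)-3-(2,5-dimethoxybenzyl)-3,4-dimethyl-2-(prop-2-en-1-yl)cyclohexan-1-one, via lithium enolate 9 (not isolated)
Conditions: Me2CuLi (MeLi, CuI), Et2O, −20 °C; then allyl bromide, HMPA, THF, −20 → 25 °C
Reagents that add atoms: lithium dimethylcuprate, [Li+].C[Cu-]C; allyl bromide, C=CCBr
Why: Three-component conjugate addition–enolate alkylation, in which the cuprate should deliver methyl to C-9 anti to the C-8 methyl and the regiodefined enolate should be allylated at C-10 by axial attack anti to the pseudoaxial arylmethyl group on C-9 (the other axial attack would be syn to an axial C-8 methyl), giving allyl trans to arylmethyl.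

Step 5
Reactants: 10 (2R,3S,4S)-3-(2,5-dimethoxybenzyl)-3,4-dimethyl-2-(prop-2-en-1-yl)cyclohexan-1-one
Product: 12 (4S,5S,6R)-5-(2,5-dimethoxybenzyl)-4,5-dimethyl-6-(prop-2-en-1-yl)cyclohex-1-en-1-yl trifluoromethanesulfonate, via kinetic lithium enolate 11 (not isolated)
Conditions: LDA, THF, −78 °C; PhNTf2, −78 → 0 °C
Reagents that add atoms: N-phenylbis(trifluoromethanesulfonimide), O=S(=O)(N(c1ccccc1)S(=O)(=O)C(F)(F)F)C(F)(F)F
Why: Kinetic deprotonation at the unhindered C-6 methylene and O-sulfonylation should give the less substituted enol triflate without touching the C-10 stereocenter.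

Step 6
Reactants: 13 3-acetyl-3-methyloxolan-2-one (α-acetyl-α-methyl-γ-butyrolactone)
Product: 14 5-bromo-3-methylpentan-2-one (racemic)
Conditions: 48% aq HBr, 90 °C
Reagents that add atoms: hydrogen bromide, Br
Why: Acid-mediated lactone opening by bromide with decarboxylation of the β-keto acid is the classical route from α-acyl lactones to γ-halo ketones; no stereocenter is controlled here.

Step 7
Reactants: 14 5-bromo-3-methylpentan-2-one
Product: 15 2-(4-bromobutan-2-yl)-2-methyl-1,3-dioxolane (racemic)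
Conditions: HOCH2CH2OH, TsOH·H2O (cat.), PhH, reflux (−H2O)
Reagents that add atoms: ethane-1,2-diol, OCCO
Why: Acid-catalysed ketalisation with azeotropic removal of water masks the ketone so that an organometallic reagent can be made from the bromide.

Step 8
Reactants: 15 2-(4-bromobutan-2-yl)-2-methyl-1,3-dioxolane; 16 4,4-dimethylcyclohex-2-en-1-one
Product: 19 (3R)-4,4-dimethyl-3-[3-(2-methyl-1,3-dioxolan-2-yl)butyl]cyclohexan-1-one (side-chain epimers), via Grignard reagent 17 (not isolated), via dialkylzinc reagent 18 (not isolated)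
Conditions: 15, Mg, THF; Zn(OMe)2 (0.5 equiv), Et2O, magnesium salts removed; then 16, Cu(OTf)2 (2 mol%), (S,R,R)-binaphthol bis(1-phenylethyl)amine phosphoramidite (4 mol%), PhMe, −30 °C
Reagents that add atoms: none
Why: Copper-catalysed asymmetric conjugate addition of a dialkylzinc reagent with a chiral phosphoramidite ligand, a reaction type established for 4,4-dimethylcyclohex-2-en-1-one, should set C-5′ by catalyst control (ligand sense chosen by analogy with cyclohex-2-en-1-one); the side-chain methine remains a mixture that converges in step 9.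

Step 9
Reactants: 19 (3R)-4,4-dimethyl-3-[3-(2-methyl-1,3-dioxolan-2-yl)butyl]cyclohexan-1-one
Product: 21 (4aS,7S)-4,4,7,8-tetramethyl-3,4,4a,5,6,7-hexahydronaphthalen-1(2H)-one, via diketone 20 (not isolated)
Conditions: 2 M HCl, THF, 25 °C; then KOH, MeOH, 65 °C
Reagents that add atoms: none
Why: Ketal hydrolysis and base-mediated intramolecular aldol condensation of the 1,7-diketone should close ring C as the only six-membered enone available, and C-8′ (γ to the carbonyl) should equilibrate through the dienolate to the epimer with its methyl pseudoaxial (allylic 1,2-strain with the C-9′ methyl), which is the required cis relationship to the C-5′ ring bond.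

Step 10
Reactants: 21 (4aS,7S)-4,4,7,8-tetramethyl-3,4,4a,5,6,7-hexahydronaphthalen-1(2H)-one
Product: 22 (1S,4aS,7S)-4,4,7,8-tetramethyl-1,2,3,4,4a,5,6,7-octahydronaphthalen-1-ol
Conditions: (R)-2-methyl-CBS-oxazaborolidine (0.2 equiv), BH3·SMe2, THF, −30 °C
Reagents that add atoms: none
Why: Corey–Bakshi–Shibata reduction, in which the (R)-oxazaborolidine (large group = the fully substituted alkene carbon) should deliver hydride under reagent control to give the (1′S)-allylic alcohol whose configuration is transferred in step 11.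

Step 11
Reactants: 22 (1S,4aS,7S)-4,4,7,8-tetramethyl-1,2,3,4,4a,5,6,7-octahydronaphthalen-1-ol
Product: 24 ethyl 2-[(1R,2S,4aS)-1,2,5,5-tetramethyl-1,2,3,4,4a,5,6,7-octahydronaphthalen-1-yl]acetate, via mixed ketene acetal 23 (not isolated)
Conditions: MeC(OEt)3, EtCO2H (cat.), xylene, 140 °C (−EtOH)
Reagents that add atoms: triethyl orthoacetate, CC(OCC)(OCC)OCC
Why: Johnson–Claisen rearrangement, in which the ketene acetal on the pseudoaxial C-1′ oxygen should rearrange suprafacially so that the CH2CO2Et group arrives at C-9′ on the face of the former C–O bond (anti to the C-8′ methyl), creating the quaternary stereocenter and moving the alkene to C1′=C10′ in one operation.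

Step 12
Reactants: 24 ethyl 2-[(1R,2S,4aS)-1,2,5,5-tetramethyl-1,2,3,4,4a,5,6,7-octahydronaphthalen-1-yl]acetate
Product: 25 2-[(1R,2S,4aS)-1,2,5,5-tetramethyl-1,2,3,4,4a,5,6,7-octahydronaphthalen-1-yl]ethan-1-ol
Conditions: LiAlH4, Et2O, 0 °C
Reagents that add atoms: none
Why: Hydride reduction of the ester to the primary alcohol affects no stereocenter and leaves the trisubstituted alkene alone.

Step 13
Reactants: 25 2-[(1R,2S,4aS)-1,2,5,5-tetramethyl-1,2,3,4,4a,5,6,7-octahydronaphthalen-1-yl]ethan-1-ol
Product: 26 (1R,2S,4aS)-1-(2-iodoethyl)-1,2,5,5-tetramethyl-1,2,3,4,4a,5,6,7-octahydronaphthalene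
Conditions: I2, PPh3, imidazole, CH2Cl2, 0 → 25 °C
Reagents that add atoms: iodine, II
Why: Appel-type iodination converts the primary alcohol into the iodide under neutral conditions that the alkene tolerates.

Step 14
Reactants: 26 (1R,2S,4aS)-1-(2-iodoethyl)-1,2,5,5-tetramethyl-1,2,3,4,4a,5,6,7-octahydronaphthalene; 12 enol triflate of ring B
Product: 29 coupled triene (the cyclohexene of 12 with OTf replaced by the 2-[(1R,2S,4aS)-1,2,5,5-tetramethyl-1,2,3,4,4a,5,6,7-octahydronaphthalen-1-yl]ethyl group), via alkyllithium 27 (not isolated), via lithium alkyl(methoxy)borate 28 (not isolated)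
Conditions: 26, t-BuLi (2.1 equiv), Et2O, −78 °C; B-methoxy-9-BBN, THF, −78 → 25 °C; then 12, Pd(dppf)Cl2 (5 mol%), K3PO4 (aq), DMF, 25 → 50 °C
Reagents that add atoms: none
Why: B-alkyl Suzuki–Miyaura coupling, in which the borate made by iodine–lithium exchange and boron capture should transfer its primary alkyl group to the cyclohexenyl triflate, joining the halves at C5–C12′ with the C5=C6 alkene in place and forming no stereocenter.

Step 15
Reactants: 29 coupled triene
Product: 31 primary alcohol (29 with the allyl group on C-10 converted into 3-hydroxypropyl), via B-alkyl-9-BBN 30 (not isolated)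
Conditions: 9-BBN (1.3 equiv), THF, 0 → 25 °C; then NaOH, H2O2, 0 °C
Reagents that add atoms: hydrogen peroxide, OO
Why: Anti-Markovnikov hydroboration–oxidation with 9-BBN should be selective for the monosubstituted allyl alkene over the two trisubstituted ring alkenes.

Step 16
Reactants: 31 primary alcohol
Product: 32 primary iodide (29 with 3-iodopropyl on C-10)
Conditions: I2, PPh3, imidazole, CH2Cl2, 0 → 25 °C
Reagents that add atoms: iodine, II
Why: Appel-type iodination of the primary alcohol under neutral conditions leaves the alkenes and the aryl ethers untouched.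

Step 17
Reactants: 32 primary iodide
Product: 33 enyne (29 with pent-4-yn-1-yl on C-10)
Conditions: LiC≡CH·H2NCH2CH2NH2, DMSO, 25 °C
Reagents that add atoms: lithium acetylide ethylenediamine complex, [Li]C#C.NCCN
Why: SN2 displacement of the unhindered primary iodide by lithium acetylide adds C-4 and C-11 as the terminal alkyne.

Step 18
Reactants: 33 enyne
Product: 35 2-{[(1S,2S,4aR,8aR)-1,2-dimethyl-5-methylidene-4a-{2-[(1R,2S,4aS)-1,2,5,5-tetramethyl-1,2,3,4,4a,5,6,7-octahydronaphthalen-1-yl]ethyl}decahydronaphthalen-1-yl]methyl}-1,4-dimethoxybenzene, via exocyclic vinylstannane 34 (not isolated)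
Conditions: Bu3SnH (1.3 equiv, slow addition), AIBN (0.2 equiv), PhH (0.01 M), 80 °C; then TsOH·H2O (5 mol%), MeOH/CH2Cl2, 0 °C
Reagents that add atoms: none
Why: The tributylstannyl radical adds reversibly to the terminal alkyne carbon C-11, the resulting vinyl radical at C-4 attacks C-5 of the ring B alkene, the secondary C-6 radical is reduced by Bu3SnH, and mild acid then replaces tin on C-11 by hydrogen to leave the C-4 methylene. The closest known reaction type is the tin hydride-mediated hydrostannylative cyclization of enynes (vinyl radical cyclization), which is known to build quaternary ring-fusion carbons. Ring A closes in the 6-exo-trig mode. The only new stereocenter, C-5, is controlled by C-10: the three-carbon tether can reach C-5 only on its own face and axial attack on the cyclohexene gives the cis-fused decalin, leaving the bulky two-carbon link to the lower decalin equatorial. The step needs 6-exo attack at the fully substituted alkene carbon in preference to 7-endo attack or intramolecular hydrogen transfer, which the short rigid allylic tether on C-10 and slow addition of Bu3SnH should secure. It also needs chemoselectivity over the ring D alkene, which follows because stannyl radical addition to alkenes is reversible and only the alkyne adduct has a ring closure open to it.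

Step 19
Reactants: 35 dimethyl ether
Product: 36 2-{[(1S,2S,4aR,8aR)-1,2-dimethyl-5-methylidene-4a-{2-[(1R,2S,4aS)-1,2,5,5-tetramethyl-1,2,3,4,4a,5,6,7-octahydronaphthalen-1-yl]ethyl}decahydronaphthalen-1-yl]methyl}benzene-1,4-diol
Conditions: NaSEt (10 equiv), DMF, 140 °C; then 1 M HCl (work-up)
Reagents that add atoms: none
Why: SN2 demethylation of both aryl methyl ethers by ethanethiolate avoids acids and oxidants, so the exocyclic and trisubstituted alkenes should survive, as they do in thiolate demethylations of related terpenyl hydroquinone dimethyl ethers.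

Step 20
Reactants: 36 hydroquinone
Product: 37 2-{[(1S,2S,4aR,8aR)-1,2-dimethyl-5-methylidene-4a-{2-[(1R,2S,4aS)-1,2,5,5-tetramethyl-1,2,3,4,4a,5,6,7-octahydronaphthalen-1-yl]ethyl}decahydronaphthalen-1-yl]methyl}benzene-1,4-diyl bis(hydrogen sulfate)
Conditions: SO3·pyridine (8 equiv), pyridine, 50 °C; then Dowex 50W (H+ form), MeOH/H2O, 0 °C
Reagents that add atoms: sulfur trioxide pyridine complex, O=S(=O)([O-])[n+]1ccccc1
Why: O-Sulfation of both phenols with the SO3·pyridine complex, followed by exchange of the pyridinium counter-ions on a proton-form resin, should give the bis(hydrogen sulfate) without touching the alkenes.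

**Compound list**

1 | propanal | CCC=O | starting material
2 | methyl vinyl ketone (but-3-en-2-one) | C=CC(C)=O | starting material
3 | (S)-2-methyl-5-oxohexanal | C[C@H](C=O)CCC(C)=O | intermediate
4 | (S)-4-methylcyclohex-2-en-1-one | C[C@H]1CCC(=O)C=C1 | intermediate
5 | 2,5-dimethoxybenzyl chloride | COc1ccc(OC)c(CCl)c1 | starting material
6 | (2,5-dimethoxybenzyl)magnesium chloride | COc1ccc(OC)c(C[Mg]Cl)c1 | intermediate
7 | trimethyl{[(3R,4S)-3-(2,5-dimethoxybenzyl)-4-methylcyclohex-1-en-1-yl]oxy}silane | C[C@H]1CCC(O[Si](C)(C)C)=C[C@@H]1Cc1cc(OC)ccc1OC | intermediate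
8 | (S)-3-(2,5-dimethoxybenzyl)-4-methylcyclohex-2-en-1-one | C[C@H]1CCC(=O)C=C1Cc1cc(OC)ccc1OC | intermediate
9 | lithium (3S,4S)-3-(2,5-dimethoxybenzyl)-3,4-dimethylcyclohex-1-en-1-olate | C[C@H]1CCC(O[Li])=C[C@@]1(C)Cc1cc(OC)ccc1OC | intermediate
10 | (2R,3S,4S)-3-(2,5-dimethoxybenzyl)-3,4-dimethyl-2-(prop-2-en-1-yl)cyclohexan-1-one | C=CC[C@H]1C(=O)CC[C@H](C)[C@]1(C)Cc1cc(OC)ccc1OC | intermediate
11 | lithium (4S,5S,6R)-5-(2,5-dimethoxybenzyl)-4,5-dimethyl-6-(prop-2-en-1-yl)cyclohex-1-en-1-olate | C=CC[C@H]1C(O[Li])=CC[C@H](C)[C@]1(C)Cc1cc(OC)ccc1OC | intermediate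
12 | (4S,5S,6R)-5-(2,5-dimethoxybenzyl)-4,5-dimethyl-6-(prop-2-en-1-yl)cyclohex-1-en-1-yl trifluoromethanesulfonate | C=CC[C@H]1C(OS(=O)(=O)C(F)(F)F)=CC[C@H](C)[C@]1(C)Cc1cc(OC)ccc1OC | intermediate
13 | 3-acetyl-3-methyloxolan-2-one | CC(=O)C1(C)CCOC1=O | starting material
14 | 5-bromo-3-methylpentan-2-one (racemic) | CC(=O)C(C)CCBr | intermediate
15 | 2-(4-bromobutan-2-yl)-2-methyl-1,3-dioxolane (racemic) | CC1(OCCO1)C(C)CCBr | intermediate
16 | 4,4-dimethylcyclohex-2-en-1-one | CC1(C)CCC(=O)C=C1 | starting material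
17 | [3-(2-methyl-1,3-dioxolan-2-yl)butyl]magnesium bromide | CC1(OCCO1)C(C)CC[Mg]Br | intermediate
18 | bis[3-(2-methyl-1,3-dioxolan-2-yl)butyl]zinc | CC1(OCCO1)C(C)CC[Zn]CCC(C)C1(C)OCCO1 | intermediate
19 | (3R)-4,4-dimethyl-3-[3-(2-methyl-1,3-dioxolan-2-yl)butyl]cyclohexan-1-one (side-chain epimers) | CC2(OCCO2)C(C)CC[C@@H]1CC(=O)CCC1(C)C | intermediate
20 | (3R)-4,4-dimethyl-3-(3-methyl-4-oxopentyl)cyclohexan-1-one (side-chain epimers) | CC(=O)C(C)CC[C@@H]1CC(=O)CCC1(C)C | intermediate
21 | (4aS,7S)-4,4,7,8-tetramethyl-3,4,4a,5,6,7-hexahydronaphthalen-1(2H)-one | CC1=C2C(=O)CCC(C)(C)[C@@H]2CC[C@@H]1C | intermediate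
22 | (1S,4aS,7S)-4,4,7,8-tetramethyl-1,2,3,4,4a,5,6,7-octahydronaphthalen-1-ol | CC1=C2[C@@H](O)CCC(C)(C)[C@@H]2CC[C@@H]1C | intermediate
23 | (1S,4aS,7S)-1-[(1-ethoxyethenyl)oxy]-4,4,7,8-tetramethyl-1,2,3,4,4a,5,6,7-octahydronaphthalene | CC1=C2[C@@H](OC(=C)OCC)CCC(C)(C)[C@@H]2CC[C@@H]1C | intermediate
24 | ethyl 2-[(1R,2S,4aS)-1,2,5,5-tetramethyl-1,2,3,4,4a,5,6,7-octahydronaphthalen-1-yl]acetate | CCOC(=O)C[C@@]1(C)C2=CCCC(C)(C)[C@@H]2CC[C@@H]1C | intermediate
25 | 2-[(1R,2S,4aS)-1,2,5,5-tetramethyl-1,2,3,4,4a,5,6,7-octahydronaphthalen-1-yl]ethan-1-ol | OCC[C@@]1(C)C2=CCCC(C)(C)[C@@H]2CC[C@@H]1C | intermediate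
26 | (1R,2S,4aS)-1-(2-iodoethyl)-1,2,5,5-tetramethyl-1,2,3,4,4a,5,6,7-octahydronaphthalene | ICC[C@@]1(C)C2=CCCC(C)(C)[C@@H]2CC[C@@H]1C | intermediate
27 | {2-[(1R,2S,4aS)-1,2,5,5-tetramethyl-1,2,3,4,4a,5,6,7-octahydronaphthalen-1-yl]ethyl}lithium | [Li]CC[C@@]1(C)C2=CCCC(C)(C)[C@@H]2CC[C@@H]1C | intermediate
28 | lithium 9-methoxy-9-{2-[(1R,2S,4aS)-1,2,5,5-tetramethyl-1,2,3,4,4a,5,6,7-octahydronaphthalen-1-yl]ethyl}-9-boranuidabicyclo[3.3.1]nonane | [Li+].CO[B-]1(CC[C@@]2(C)C3=CCCC(C)(C)[C@@H]3CC[C@@H]2C)C4CCCC1CCC4 | intermediate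
29 | coupled triene: ring B cyclohexene of 12 with OTf replaced by the 2-(lower decalinyl)ethyl group of 26; allyl on C-10 | C=CC[C@H]1C(CC[C@@]2(C)C3=CCCC(C)(C)[C@@H]3CC[C@@H]2C)=CC[C@H](C)[C@]1(C)Cc1cc(OC)ccc1OC | intermediate
30 | B-alkyl-9-BBN: 29 with the allyl terminus bonded to the boron of 9-borabicyclo[3.3.1]nonane | C(CC[C@H]1C(CC[C@@]2(C)C3=CCCC(C)(C)[C@@H]3CC[C@@H]2C)=CC[C@H](C)[C@]1(C)Cc1cc(OC)ccc1OC)B4C5CCCC4CCC5 | intermediate
31 | primary alcohol: 29 with 3-hydroxypropyl on C-10 | OCCC[C@H]1C(CC[C@@]2(C)C3=CCCC(C)(C)[C@@H]3CC[C@@H]2C)=CC[C@H](C)[C@]1(C)Cc1cc(OC)ccc1OC | intermediate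
32 | primary iodide: 29 with 3-iodopropyl on C-10 | ICCC[C@H]1C(CC[C@@]2(C)C3=CCCC(C)(C)[C@@H]3CC[C@@H]2C)=CC[C@H](C)[C@]1(C)Cc1cc(OC)ccc1OC | intermediate
33 | enyne: 29 with pent-4-yn-1-yl on C-10 | C#CCCC[C@H]1C(CC[C@@]2(C)C3=CCCC(C)(C)[C@@H]3CC[C@@H]2C)=CC[C@H](C)[C@]1(C)Cc1cc(OC)ccc1OC | intermediate
34 | exocyclic vinylstannane: 35 carrying SnBu3 on C-11 (E/Z mixture) | CCCC[Sn](CCCC)(CCCC)C=C1CCC[C@H]2[C@]1(CC[C@@]1(C)C3=CCCC(C)(C)[C@@H]3CC[C@@H]1C)CC[C@H](C)[C@]2(C)Cc1cc(OC)ccc1OC | intermediate
35 | 2-{[(1S,2S,4aR,8aR)-1,2-dimethyl-5-methylidene-4a-{2-[(1R,2S,4aS)-1,2,5,5-tetramethyl-1,2,3,4,4a,5,6,7-octahydronaphthalen-1-yl]ethyl}decahydronaphthalen-1-yl]methyl}-1,4-dimethoxybenzene | C=C1CCC[C@H]2[C@]1(CC[C@@]1(C)C3=CCCC(C)(C)[C@@H]3CC[C@@H]1C)CC[C@H](C)[C@]2(C)Cc1cc(OC)ccc1OC | intermediate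
36 | 2-{[(1S,2S,4aR,8aR)-1,2-dimethyl-5-methylidene-4a-{2-[(1R,2S,4aS)-1,2,5,5-tetramethyl-1,2,3,4,4a,5,6,7-octahydronaphthalen-1-yl]ethyl}decahydronaphthalen-1-yl]methyl}benzene-1,4-diol | C=C1CCC[C@H]2[C@]1(CC[C@@]1(C)C3=CCCC(C)(C)[C@@H]3CC[C@@H]1C)CC[C@H](C)[C@]2(C)Cc1cc(O)ccc1O | intermediate
37 | 2-{[(1S,2S,4aR,8aR)-1,2-dimethyl-5-methylidene-4a-{2-[(1R,2S,4aS)-1,2,5,5-tetramethyl-1,2,3,4,4a,5,6,7-octahydronaphthalen-1-yl]ethyl}decahydronaphthalen-1-yl]methyl}benzene-1,4-diyl bis(hydrogen sulfate) | C=C1CCC[C@H]2[C@]1(CC[C@@]1(C)C3=CCCC(C)(C)[C@@H]3CC[C@@H]1C)CC[C@H](C)[C@]2(C)Cc1cc(OS(=O)(=O)O)ccc1OS(=O)(=O)O | target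

**Totals**

Total step count: 20. Longest linear sequence: 15 steps (13 → 37; steps 6 to 13 and 14 to 20).

**Steps most likely to fail**

Step 18. The vinyl radical may be reduced, or may abstract hydrogen intramolecularly from C-1 or the allylic C-10, before it adds to the fully substituted C-5. The cyclized homoallylic radical may also rearrange by ring expansion at low tin hydride concentration, and cis selectivity may erode because the attack is syn to the axial C-9 methyl. The fallback sets out from enyne 33 and replaces the radical chain by a palladium hydride-mediated reductive cyclization (Pd2(dba)3·CHCl3, AcOH, Et3SiH, PhMe). Hydropalladation would place palladium on C-4, syn insertion of the C5=C6 alkene through the tether would enforce the cis fusion, and the silane would reduce the alkylpalladium intermediate. It comes back to the route at 35 and makes no new compound (F0).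

Step 11. The allylic alcohol may ionise under the acidic, hot conditions and dehydrate to a diene, and the sigmatropic shift onto the fully substituted C-9′ next to the C-8′ methyl may be slow. The fallback sets out from alcohol 22 and uses an Ireland–Claisen rearrangement under basic, low-temperature conditions. Acetylation (Ac2O, DMAP, Et3N) would give the allylic acetate F1; LDA and TMSCl in THF at −78 °C would give its trimethylsilyl ketene acetal F2; warming to 60 °C would rearrange F2 with the same suprafacial chirality transfer to the trimethylsilyl ester F3. Reduction of crude F3 with LiAlH4 comes back to the route at alcohol 25.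

Step 4. C-allylation of the hindered enolate next to the new quaternary carbon may be slow, with proton transfer to regioisomeric enolates, O-allylation and double alkylation, and facial control at C-10 may be incomplete. The fallback sets out from enone 8 and forms the C-10–allyl bond by Tsuji decarboxylative allylation. Me2CuLi followed by allyl chloroformate would trap enolate 9 as the allyl enol carbonate F4, and Pd(PPh3)4 (cat.) in THF would release the same enolate regiospecifically as an ion pair with an allylpalladium cation under neutral conditions. Loss of carbon dioxide and C-allylation come back to the route at ketone 10.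

**Further compounds**

F0 | step 18 | none | none
F1 | step 11 | (1S,4aS,7S)-4,4,7,8-tetramethyl-1,2,3,4,4a,5,6,7-octahydronaphthalen-1-yl acetate | CC1=C2[C@@H](OC(C)=O)CCC(C)(C)[C@@H]2CC[C@@H]1C
F2 | step 11 | trimethylsilyl ketene acetal of F1 | CC1=C2[C@@H](OC(=C)O[Si](C)(C)C)CCC(C)(C)[C@@H]2CC[C@@H]1C
F3 | step 11 | trimethylsilyl 2-[(1R,2S,4aS)-1,2,5,5-tetramethyl-1,2,3,4,4a,5,6,7-octahydronaphthalen-1-yl]acetate | C[Si](C)(C)OC(=O)C[C@@]1(C)C2=CCCC(C)(C)[C@@H]2CC[C@@H]1C
F4 | step 4 | allyl (3S,4S)-3-(2,5-dimethoxybenzyl)-3,4-dimethylcyclohex-1-en-1-yl carbonate | C[C@H]1CCC(OC(=O)OCC=C)=C[C@@]1(C)Cc1cc(OC)ccc1OC
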